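**Retrosynthetic overview**
1. Target 26 comes from diketone 22 by two substrate-controlled carbonyl reductions (C12, then C6), acetylation at O12 and global desilylation.
2. Diketone 22 comes from silyl bis-enol ether 21 by oxidative C7–C11 coupling. C7–C11 is the central bond of the 1,4-dioxygenated chain O–C6–C7–C11–C12–O. At the diketone level C7 (α-carbon of the ketone in the seven-membered ring) and C11 (α'-carbon of the side-chain ethyl enone) are both enolate carbons, i.e. of like donor polarity, so they are joined by oxidation through a temporary O–Si–O tether.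
3. Bis-enol ether 21 comes from cyclic silyl enol ether 13 and enone 17 (from cross-metathesis).
4. Enol ether 13 comes from ring-closing metathesis of 12 (seven-membered ring formed last, enol double bond fixed at C6=C7). Compound 12 comes from (R)-carvone by photo-Wolff ring contraction (five-membered ring formed first), after C9 has been set by allylboration.

Key step: step 13

Remark: dictyol-type locants are used throughout (C1/C5 ring fusion, C3=C4 with the methyl on C4, C6 ring carbinol, C7 side-chain-bearing ring carbon, C8 CH2, C9 allylic carbinol, C10 exo-methylene carbon, C11 CHMe, C12 CHOAc, C13=C14, C15 CMe2OH); the given SMILES corresponds to 1R,5S,6R,7S,9R,11R,12S with a trans ring fusion.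

**Step 1**
Reactants: 1 (R)-(–)-carvone
Product: 2 (5R)-5-(3-chloroprop-1-en-2-yl)-2-methylcyclohex-2-en-1-one
Conditions: Ca(OCl)2, CO2 (dry ice), CH2Cl2/H2O, 0 °C
Reagents that add atoms: calcium hypochlorite [Ca+2].[O-]Cl.[O-]Cl
Why: Ene-type allylic chlorination by HOCl should take place only at the electron-rich isopropenyl group, because the enone double bond is deactivated; the carvone stereocentre (later C1) is untouched.

**Step 2**
Reactants: 2 (5R)-5-(3-chloroprop-1-en-2-yl)-2-methylcyclohex-2-en-1-one
Product: 3 2-[(1R)-4-methyl-5-oxocyclohex-3-en-1-yl]prop-2-enal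
Conditions: NMO (3 equiv), NaI (0.1 equiv), NaHCO3, MeCN, 40 °C
Reagents that add atoms: N-methylmorpholine N-oxide C[N+]1([O-])CCOCC1
Why: Amine N-oxide (Ganem/Kornblum-type) oxidation: iodide-assisted SN2 of the allylic chloride by the N-oxide oxygen and base-induced collapse of the alkoxyammonium salt should give the 2-substituted acrolein without touching the enone.

**Step 3**
Reactants: 3 2-[(1R)-4-methyl-5-oxocyclohex-3-en-1-yl]prop-2-enal
Product: 4 (5R)-5-[(3R)-3-hydroxyhexa-1,5-dien-2-yl]-2-methylcyclohex-2-en-1-one
Conditions: (+)-Ipc2B(allyl) [from (–)-α-pinene], Et2O, –78 °C; then ethanolamine, rt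
Reagents that add atoms: (+)-B-allyldiisopinocampheylborane C=CCB([C@H]1C[C@H]2C[C@@H]([C@@H]1C)C2(C)C)[C@H]3C[C@H]4C[C@@H]([C@@H]3C)C4(C)C
Why: Brown asymmetric allylboration through a chair Zimmerman–Traxler transition state; the reagent should control Re-face attack on the aldehyde (far more reactive than the enone carbonyl) and set the carbinol (later C9) as R, and the non-oxidative work-up spares the enone.

**Step 4**
Reactants: 4 (5R)-5-[(3R)-3-hydroxyhexa-1,5-dien-2-yl]-2-methylcyclohex-2-en-1-one
Product: 5 (5R)-5-[(3R)-3-(tert-butyldimethylsilyloxy)hexa-1,5-dien-2-yl]-2-methylcyclohex-2-en-1-one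
Conditions: TBSCl, imidazole, DMF, rt
Reagents that add atoms: tert-butyldimethylsilyl chloride CC(C)(C)[Si](C)(C)Cl
Why: Standard silylation of a secondary allylic alcohol; the TBS ether survives all later basic, photochemical and oxidative steps.

**Step 5**
Reactants: 5 (5R)-5-[(3R)-3-(tert-butyldimethylsilyloxy)hexa-1,5-dien-2-yl]-2-methylcyclohex-2-en-1-one
Product: 7 6-diazo-5-[(3R)-3-(tert-butyldimethylsilyloxy)hexa-1,5-dien-2-yl]-2-methylcyclohex-2-en-1-one (ring stereocentre as in 5), via trifluoroacetyl ketone 6 (not isolated)
Conditions: LiHMDS, THF, –78 °C; CF3CO2CH2CF3; then MsN3, Et3N, H2O, MeCN, rt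
Reagents that add atoms: methanesulfonyl azide CS(=O)(=O)N=[N+]=[N-]
Why: Detrifluoroacetylative diazo transfer (Danheiser): the kinetic α'-enolate is trifluoroacetylated and the activated 1,3-dicarbonyl accepts the diazo group from MsN3 with loss of the trifluoroacetyl group, which is the standard route to α'-diazo enones.

**Step 6**
Reactants: 7 6-diazo-5-[(3R)-3-(tert-butyldimethylsilyloxy)hexa-1,5-dien-2-yl]-2-methylcyclohex-2-en-1-one
Product: 9 methyl (1S,5R)-5-[(3R)-3-(tert-butyldimethylsilyloxy)hexa-1,5-dien-2-yl]-2-methylcyclopent-2-ene-1-carboxylate, via cis ester 8 (not isolated)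
Conditions: hν (Hg lamp, Pyrex), MeOH, 20 °C; then NaOMe (0.2 equiv), MeOH, 0 °C, AcOH quench
Reagents that add atoms: methanol CO
Why: Photochemical Wolff ring contraction (1,2-shift of the alkenyl carbon) should give a vinylketene that methanol traps as the β,γ-unsaturated ester, expected cis-rich by protonation anti to the neighbouring substituent; brief methoxide equilibration through the ester enolate, which reprotonates fastest at the α-carbon, should then set C5 trans to the C1 substituent under thermodynamic control.

**Step 7**
Reactants: 9 methyl (1S,5R)-5-[(3R)-3-(tert-butyldimethylsilyloxy)hexa-1,5-dien-2-yl]-2-methylcyclopent-2-ene-1-carboxylate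
Product: 11 1-[(1S,5R)-5-[(3R)-3-(tert-butyldimethylsilyloxy)hexa-1,5-dien-2-yl]-2-methylcyclopent-2-en-1-yl]ethan-1-one, via Weinreb amide 10 (not isolated)
Conditions: MeNHOMe·HCl, iPrMgCl, THF, –20 °C; then MeMgBr, –20 → 0 °C
Reagents that add atoms: methylmagnesium bromide C[Mg]Br
Why: One-pot Weinreb ketone synthesis; the chelated tetrahedral intermediate prevents over-addition and keeps the ketone masked, so C5 is not enolised before work-up.

**Step 8**
Reactants: 11 1-[(1S,5R)-5-[(3R)-3-(tert-butyldimethylsilyloxy)hexa-1,5-dien-2-yl]-2-methylcyclopent-2-en-1-yl]ethan-1-one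
Product: 12 trimethylsilyl enol ether of 11 on the methyl side (1-substituted ethenyl trimethylsilyl ether, 1S,5R,3'R)
Conditions: LDA, TMSCl (in situ quench), THF, –78 °C; Et3N
Reagents that add atoms: chlorotrimethylsilane C[Si](C)(C)Cl
Why: Kinetic deprotonation of a methyl ketone by LDA should occur at the unhindered methyl group, not at the hindered C5 methine, and the in situ silyl trap fixes the terminal enol ether without touching C5.

**Step 9**
Reactants: 12 trimethylsilyl enol ether of 11
Product: 13 (1R,5S,9R)-9-(tert-butyldimethylsilyloxy)-6-(trimethylsilyloxy)hydroazulene with C3=C4 (4-methyl), C6=C7 and 10-methylidene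
Conditions: Grubbs II (5 mol %), CH2Cl2 (0.005 M), 40 °C; used without chromatography
Reagents that add atoms: none
Why: Ring-closing metathesis of a terminal alkene with a 1,1-disubstituted silyl enol ether (known for five- to seven-membered cyclic silyl enol ethers) should close the seven-membered ring and place the enol double bond at C6=C7; the exo-methylene and the trisubstituted cyclopentene are poor metathesis partners.

**Step 10**
Reactants: 14 pent-1-en-3-one; 15 2-methylbut-3-en-2-ol
Product: 16 (E)-6-hydroxy-6-methylhept-4-en-3-one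
Conditions: Hoveyda–Grubbs II (3 mol %), 15 (3 equiv), CH2Cl2, 40 °C
Reagents that add atoms: none
Why: Olefin cross-metathesis of an electron-poor vinyl ketone with a tertiary allylic alcohol, two partners that homodimerise slowly, should give the E-enone under thermodynamic control.

**Step 11**
Reactants: 16 (E)-6-hydroxy-6-methylhept-4-en-3-one
Product: 17 (E)-6-methyl-6-(triethylsilyloxy)hept-4-en-3-one
Conditions: TESOTf, 2,6-lutidine, CH2Cl2, –78 → 0 °C
Reagents that add atoms: triethylsilyl trifluoromethanesulfonate CC[Si](CC)(CC)OS(=O)(=O)C(F)(F)F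
Why: Silyl triflate silylation of a tertiary alcohol; the enone has no γ-hydrogen, so only the ethyl group can be enolised later.

**Step 12**
Reactants: 13 cyclic trimethylsilyl enol ether; 17 (E)-6-methyl-6-(triethylsilyloxy)hept-4-en-3-one
Product: 21 diisopropylsilyl bis-enol ether joining O6 of the ring enol (C6=C7) and O12 of the (11Z,13E)-dienol, via lithium (Z)-dienolate 18 (not isolated), via chlorosilyl dienol ether 19 (not isolated), via ring lithium enolate 20 (not isolated)
Conditions: (a) 17, LDA, THF/DMPU, –78 °C; iPr2SiCl2 (1.0 equiv), –78 → 0 °C; (b) 13, MeLi, THF, 0 °C; (c) b added to a, –78 °C → rt; filtration through Et3N-deactivated silica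
Reagents that add atoms: dichlorodiisopropylsilane CC(C)[Si](Cl)(Cl)C(C)C
Why: Sequential O-silylation of two lithium enolates with a hindered dichlorosilane (first chloride substituted selectively) is the known route to unsymmetrical silyl bis-enol ethers; MeLi cleavage of the TMS enol ether gives the C6=C7 enolate regiospecifically, and the alkenyl ethyl ketone should give the Z(O)-dienolate as aryl ethyl ketones do.

**Step 13**
Reactants: 21 diisopropylsilyl bis-enol ether
Product: 22 (1R,5S,7S,9R)-9-(tert-butyldimethylsilyloxy)-4-methyl-10-methylidene-7-[(2R,4E)-6-methyl-3-oxo-6-(triethylsilyloxy)hept-4-en-2-yl]hydroazul-3-en-6-one (1,4-diketone)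
Conditions: CAN (2.2 equiv), NaHCO3 (4.4 equiv), MeCN/EtCN (6:1), –30 → –10 °C
Reagents that add atoms: none
Why: Ce(IV) should remove one electron from the more electron-rich 2-silyloxydiene half of 21, the radical cation is captured at C11 by C7 of the tethered ring enol ether, and a second one-electron oxidation with loss of the iPr2Si unit gives the 1,4-diketone. The closest known reaction type is the CAN-mediated oxidative coupling of unsymmetrical dialkylsilyl bis-enol ethers (silicon-tethered ketone enolate heterocoupling). The only ring closed is the temporary seven-membered 1,3-dioxa-2-silacycloheptane, formed by bonding of the two enol β-carbons and destroyed again when silicon leaves, so no ring of the target is formed here. C7 should be set by attack on the β-face of the ring enol ether, anti to the C5–C4 bond (held pseudoaxial on the α-face by A1,3 strain with the enol oxygen) and to the α-oriented C9 silyloxy group; C11 is set relative to C7 by the staggered, twisted transition state enforced by the short O–Si–O tether, in which the ring enol (C8 trans to oxygen) and the (Z)-dienol (methyl cis to oxygen) must use faces of the same sense, which corresponds to 7S,11R. The step needs hetero- over homocoupling (secured by the tether), C11 over C14 regioselectivity in the dienol radical cation (seven- versus nine-membered transition state, C14 next to a quaternary carbon) and chemoselectivity over the isolated alkenes (silyl enol ethers are oxidised at far lower potential, NaHCO3 buffers the acid).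

**Step 14**
Reactants: 22 1,4-diketone
Product: 23 12S allylic alcohol (C6 ketone retained)
Conditions: NaBH4, CeCl3·7H2O, MeOH, –78 °C
Reagents that add atoms: none
Why: Luche 1,2-reduction should reduce the conjugated C12 ketone ahead of the hindered, doubly α-branched C6 ketone, and Felkin–Anh addition (ring carbon C7 as the large group at C11) should give the 11,12-anti relationship, i.e. 12S.

**Step 15**
Reactants: 23 12S allylic alcohol
Product: 24 12-acetate
Conditions: Ac2O, pyridine, DMAP (cat.), CH2Cl2, 0 °C
Reagents that add atoms: acetic anhydride CC(=O)OC(C)=O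
Why: Acylation of the only free hydroxyl group; short exposure to weak base at 0 °C should leave the C5 and C7 α-stereocentres intact.

**Step 16**
Reactants: 24 12-acetate
Product: 25 6R alcohol (9-O-TBS, 15-O-TES, 12-OAc)
Conditions: NaBH4, CeCl3·7H2O, MeOH, –40 → 0 °C
Reagents that add atoms: none
Why: Borohydride should attack the C6 ketone from the α-face, anti to the β-oriented C7 side chain and along the axial trajectory, giving the equatorial 6β-alcohol cis to the side chain (6R); the acetate is stable under these nearly neutral conditions.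

**Step 17**
Reactants: 25 6R alcohol
Product: 26 target (1R,5S,6R,7S,9R,11R,12S)
Conditions: HF·pyridine, pyridine, THF, 0 °C → rt
Reagents that add atoms: none
Why: Buffered fluoride desilylation should remove the TES and TBS groups without acetate migration or ionisation of the allylic acetate/tertiary allylic alcohol system.

**Compound list**
1 | (R)-(–)-carvone | CC1=CC[C@H](CC1=O)C(C)=C | starting material
2 | (5R)-5-(3-chloroprop-1-en-2-yl)-2-methylcyclohex-2-en-1-one | CC1=CC[C@H](CC1=O)C(=C)CCl | intermediate
3 | 2-[(1R)-4-methyl-5-oxocyclohex-3-en-1-yl]prop-2-enal | CC1=CC[C@H](CC1=O)C(=C)C=O | intermediate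
4 | (5R)-5-[(3R)-3-hydroxyhexa-1,5-dien-2-yl]-2-methylcyclohex-2-en-1-one | CC1=CC[C@H](CC1=O)C(=C)[C@H](O)CC=C | intermediate
5 | TBS ether of 4 | CC1=CC[C@H](CC1=O)C(=C)[C@H](O[Si](C)(C)C(C)(C)C)CC=C | intermediate
6 | 6-trifluoroacetyl derivative of 5 (enol form) | CC1=CC[C@H](C(C(=O)C(F)(F)F)=C1O)C(=C)[C@H](O[Si](C)(C)C(C)(C)C)CC=C | intermediate (not isolated)
7 | 6-diazo derivative of 5 | CC1=CC[C@H](C(=[N+]=[N-])C1=O)C(=C)[C@H](O[Si](C)(C)C(C)(C)C)CC=C | intermediate
8 | methyl (1R,5R)-5-[(3R)-3-(TBS-oxy)hexa-1,5-dien-2-yl]-2-methylcyclopent-2-ene-1-carboxylate (cis) | COC(=O)[C@H]1C(C)=CC[C@H]1C(=C)[C@H](O[Si](C)(C)C(C)(C)C)CC=C | intermediate (not isolated)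
9 | methyl (1S,5R)-5-[(3R)-3-(TBS-oxy)hexa-1,5-dien-2-yl]-2-methylcyclopent-2-ene-1-carboxylate (trans) | COC(=O)[C@@H]1C(C)=CC[C@H]1C(=C)[C@H](O[Si](C)(C)C(C)(C)C)CC=C | intermediate
10 | N-methoxy-N-methyl amide corresponding to 9 | CON(C)C(=O)[C@@H]1C(C)=CC[C@H]1C(=C)[C@H](O[Si](C)(C)C(C)(C)C)CC=C | intermediate (not isolated)
11 | methyl ketone (1S,5R,3'R) | CC(=O)[C@@H]1C(C)=CC[C@H]1C(=C)[C@H](O[Si](C)(C)C(C)(C)C)CC=C | intermediate
12 | terminal TMS enol ether of 11 | C=C(O[Si](C)(C)C)[C@@H]1C(C)=CC[C@H]1C(=C)[C@H](O[Si](C)(C)C(C)(C)C)CC=C | intermediate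
13 | cyclic TMS enol ether (hydroazulene, C6=C7) | C=C1[C@H](O[Si](C)(C)C(C)(C)C)CC=C(O[Si](C)(C)C)[C@@H]2C(C)=CC[C@@H]12 | intermediate
14 | pent-1-en-3-one | CCC(=O)C=C | starting material
15 | 2-methylbut-3-en-2-ol | CC(C)(O)C=C | starting material
16 | (E)-6-hydroxy-6-methylhept-4-en-3-one | CCC(=O)/C=C/C(C)(C)O | intermediate
17 | (E)-6-methyl-6-(triethylsilyloxy)hept-4-en-3-one | CCC(=O)/C=C/C(C)(C)O[Si](CC)(CC)CC | intermediate
18 | lithium (Z)-dienolate of 17 | C/C=C(\O[Li])/C=C/C(C)(C)O[Si](CC)(CC)CC | intermediate (not isolated)
19 | chloro(diisopropyl)silyl (Z)-dienol ether of 17 | C/C=C(\O[Si](Cl)(C(C)C)C(C)C)/C=C/C(C)(C)O[Si](CC)(CC)CC | intermediate (not isolated)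
20 | ring lithium enolate (C6=C7) | C=C1[C@H](O[Si](C)(C)C(C)(C)C)CC=C(O[Li])[C@@H]2C(C)=CC[C@@H]12 | intermediate (not isolated)
21 | diisopropylsilyl bis-enol ether | C=C1[C@H](O[Si](C)(C)C(C)(C)C)CC=C(O[Si](C(C)C)(C(C)C)O\C(=C/C)\C=C\C(C)(C)O[Si](CC)(CC)CC)[C@@H]2C(C)=CC[C@@H]12 | intermediate
22 | 1,4-diketone (1R,5S,7S,9R,11R) | C=C1[C@H](O[Si](C)(C)C(C)(C)C)C[C@@H]([C@@H](C)C(=O)/C=C/C(C)(C)O[Si](CC)(CC)CC)C(=O)[C@@H]2C(C)=CC[C@@H]12 | intermediate
23 | 12S allylic alcohol | C=C1[C@H](O[Si](C)(C)C(C)(C)C)C[C@@H]([C@@H](C)[C@H](/C=C/C(C)(C)O[Si](CC)(CC)CC)O)C(=O)[C@@H]2C(C)=CC[C@@H]12 | intermediate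
24 | 12-acetate | C=C1[C@H](O[Si](C)(C)C(C)(C)C)C[C@@H]([C@@H](C)[C@H](/C=C/C(C)(C)O[Si](CC)(CC)CC)OC(C)=O)C(=O)[C@@H]2C(C)=CC[C@@H]12 | intermediate
25 | 6R alcohol, bis-silyl ether | C=C1[C@H](O[Si](C)(C)C(C)(C)C)C[C@@H]([C@@H](C)[C@H](/C=C/C(C)(C)O[Si](CC)(CC)CC)OC(C)=O)[C@@H](O)[C@@H]2C(C)=CC[C@@H]12 | intermediate
26 | CNP0213969.2 | C=C1[C@H](O)C[C@@H]([C@@H](C)[C@H](/C=C/C(C)(C)O)OC(C)=O)[C@@H](O)[C@@H]2C(C)=CC[C@@H]12 | target

**Step count and risks**
Total step count: 17. Longest linear sequence: 15 (steps 1–9, 12–17).

Step 13 is the most likely to fail. The twisted transition state may pair the enol faces with the other topicity, the ring enol ether may be attacked from its α-face, the radical cation may lose the doubly allylic C5 proton, or the silyloxydiene may react at C14. The fallback sets out from 13 and 17 and replaces the tethered one-electron coupling by an untethered two-electron umpolung. Enone 17 is converted with LDA and TMSCl into its trimethylsilyl dienol ether F1. Compound 13 is treated with PhI(OAc)2 and BF3·OEt2 in CH2Cl2 at –78 °C to form the ring enolonium species, which F1 attacks at C7 (known cross-coupling of two different silyl enol ethers through enolonium intermediates). This gives diketone 22 through an open transition state; diastereomers are separated, and the route is rejoined at 22.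

Step 6 is second. The C3=C4 double bond may migrate into conjugation with the ester during the methoxide equilibration, or the cis to trans equilibration may stay incomplete. The fallback sets out from 5 and replaces protonation by a stereospecific 1,2-shift. Compound 5 is brominated at the α'-carbon through its kinetic lithium enolate (LiHMDS, THF, –78 °C, then NBS), the bromine entering trans to the neighbouring substituent, to give trans bromo ketone F2. Silver(I)-assisted quasi-Favorskii (semibenzilic) rearrangement in methanol (AgBF4, MeOH, 2,6-lutidine) moves the alkenyl ring carbon onto the bromine-bearing carbon with inversion. This should give the trans ester directly without an enolate at the new stereocentre, and the route is rejoined at 9.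

Step 14 is third. Felkin–Anh facial selectivity at the C12 ketone may be low, or the C6 ketone may be reduced too early. The fallback sets out from 22 and replaces facial control by stereospecific substitution. The same reduction is run, the 12-epi alcohol F3 is separated, and it is esterified under Mitsunobu conditions (PPh3, DIAD, AcOH, toluene, 0 °C). The acetate is introduced with inversion at C12, and the route is rejoined at 24.

**Further compounds**
F1 | step 13 | trimethylsilyl (Z)-dienol ether of 17 | C/C=C(\O[Si](C)(C)C)/C=C/C(C)(C)O[Si](CC)(CC)CC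
F2 | step 6 | 6-bromo derivative of 5, bromine trans to the C5 substituent | CC1=CC[C@H]([C@H](Br)C1=O)C(=C)[C@H](O[Si](C)(C)C(C)(C)C)CC=C
F3 | step 14 | 12-epi (12R) alcohol | C=C1[C@H](O[Si](C)(C)C(C)(C)C)C[C@@H]([C@@H](C)[C@@H](/C=C/C(C)(C)O[Si](CC)(CC)CC)O)C(=O)[C@@H]2C(C)=CC[C@@H]12
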